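## The problem

The target 20 is a flavonol, a 2-aryl-3-hydroxy-4H-chromen-4-one, whose pyranone ring C is fused to a benzene ring A substituted at every carbon except C6 (5-OH, 7-O-prenyl, 8-OMe and O1 on C8a) and which carries a 4-hydroxy-3-methoxyphenyl ring B on C2. There is no stereocentre, so no centre can steer another and the difficulty is regiochemical throughout. Ring A has two oxygen-bearing carbons ortho to C4a, and whichever becomes C8a decides whether the methoxy group ends at C8, as wanted, or at C6. The prenyl group must sit on O7 only, and as an allylic aryl ether it rules out hydrogenolysis, boron or aluminium halides, strong acid and high temperature, so the 3-, 5- and 4'-hydroxyls need protecting groups that leave under mild acid. The 3-oxygen is best carried in from the start, because late oxidation at C3 would compete with the prenyl double bond. The enabling feature is ring A itself: oxygen on C5, C7 and C8 with hydrogen on C6 is the pattern of the four-carbon chain of methyl 4-methoxyacetoacetate 1, and C4a–C8a with the C4 carbon on C4a is an alkynoate. If that alkynoate carries bromine on its β-carbon, ring A is formed with a halogen at C8a, and the two ortho positions are distinct from the outset.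

## Retrosynthesis

**20 ⇒ 19.** Only three O–CH2OMe acetal bonds are cut, on O3, O5 and O4'. Methoxymethyl (MOM) is preferred to benzyl or methyl because it leaves in dilute acid, which the prenyl ether should tolerate. The forward step must cleave the acetals without ionising the allylic ether.

**19 ⇒ 18.** Ring C is opened at O1–C8a. The neighbouring cut, O1–C2 (dehydrative closure of a 2-hydroxyaryl diketone), would need the C8a oxygen in place and distinguished from O5. Cutting O1–C8a lets a bromine mark C8a instead. Precursor 18 is an open-chain, largely enolised 1,3-diketone with an aryl bromide ortho to the ketone. The forward reaction is an intramolecular copper-catalysed O-arylation, in which only the distal carbonyl oxygen can reach the C–Br carbon through a six-membered ring.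

**18 ⇒ 11 + 16 (through acid chloride 17).** The C3–C4 bond is cut. The other seam, C2–C3, would need a ring A α-alkoxyacetophenone, which the ring A synthesis does not supply, whereas the benzannulation delivers a carboxyl carbon on C4a. This cut halves the molecule into benzoic acid 11 and α-alkoxy ketone 16. The forward step must C-acylate a ketone enolate with a di-ortho-substituted aroyl chloride.

**16 ⇒ 15 ⇒ 13 ⇒ 12.** The C3 oxygen is installed on acetovanillone 12 by α-bromination to 13 and exchange of bromide for oxygen through formate ester 14 to ketol 15. One MOM protection then covers both the phenol and the new alcohol. No skeletal bond is made.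

**11 ⇒ 10 ⇒ 9 ⇒ 7 + 8.** These are functional-group changes on the finished arene. The O7–prenyl bond is cut first (7 + prenyl bromide 8), relying on 7 having one free and one ester-chelated hydroxyl. MOM then goes on the chelated hydroxyl (10), and only then is the hindered ester hydrolysed (11).

**7 ⇒ 3 + 5 (through cycloadduct 6).** Ring A is cut at C4a–C5 and C8–C8a, giving diene 3 and methyl 3-bromopropiolate 5. Functionalising a preformed arene is the obvious alternative, but it fails on regiochemistry: electrophilic bromination of the bromine-free analogue of 7 would go between the two hydroxyls, not next to the ester. The cycloaddition places Br, OMe, OH, H, OH and CO2Me in one operation. The forward reaction must be regioselective and must close the ring without expelling bromide.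

**3 ⇒ 2 ⇒ 1 and 5 ⇒ 4.** Diene 3 is the bis-silyl dienolate of ketoester 1, made in two stages via enol ether 2. Bromoalkyne 5 comes from methyl propiolate 4 by silver-catalysed bromination.

## Roads not taken

**Alternative 1: carbon monoxide as C2.** The cut is on both sides of C2 (C1'–C2 and C2–C3). The enolate of the ring A ketone 1-[2-hydroxy-3-methoxy-6-(methoxymethoxy)-4-(prenyloxy)phenyl]-2-(methoxymethoxy)ethan-1-one A2 is joined to the ring B bromide 4-bromo-2-methoxy-1-(methoxymethoxy)benzene A3 and carbon monoxide under Pd(dba)2/Xantphos, giving the diketone A1.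
- Merits: A1 has a free ortho hydroxyl, so one acid treatment could close ring C and remove the acetals. That endgame is shorter than steps 11–13 here, and it avoids a hindered acid chloride. Bromide A3 is a simple, readily prepared coupling partner.
- Weak points: A2 is an acetophenone with two ortho oxygens that must be told apart by selective protection, so the regiochemical question is moved, not solved. The coupling also has to tolerate a free phenol and an α-alkoxy enolate, with direct (non-carbonylative) α-arylation by A3 and retro-Claisen cleavage of A1 as competitors. In the acid closure the MOM group on the other ortho oxygen falls off under the same conditions, so closure through the wrong oxygen is not excluded.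
- Comparison: the chosen plan has more steps, but its C8a is a C–Br carbon and cannot be confused with C5.

**Alternative 2: thermal pyrone annulation of a symmetric resorcinol.** The cut is C4–C4a and O1–C2. The resorcinol 5-(benzyloxy)-2-methoxybenzene-1,3-diol A5 and the keto ester ethyl 2-(benzyloxy)-3-[4-(benzyloxy)-3-methoxyphenyl]-3-oxopropanoate A6 are heated neat at about 240 °C (Mentzer-type condensation) to give the flavonol ether A4.
- Merits: the symmetry of A5 settles the ring A regiochemistry as rigorously as the bromine does here. One step gives the whole skeleton with O3 in place, and the 7-hydroxyl of A4 is the only free one, so prenylation is unambiguous. From A5 and A6 this is the shortest road.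
- Weak points: after prenylation of A4 three benzyl ethers must be removed next to a prenyl ether. Hydrogenolysis attacks the alkene and the allylic C–O bond, and boron halides cleave the prenyl ether. Groups that survive 240 °C and still leave under mild acid are hard to find. A5 needs a multistep preparation, and keto ester A6 must itself withstand the temperature of the condensation.
- Comparison: the chosen plan is longer but runs below 100 °C with protecting groups compatible with the prenyl ether.

**Alternative 3: carbonylative alkynylation and cyclisation.** The cut is C4a–C4, C4–C3 and O1–C2. The iodoresorcinol 4-iodo-2-methoxy-5-(methoxymethoxy)benzene-1,3-diol A8, carbon monoxide and the arylacetylene 4-ethynyl-2-methoxy-1-(methoxymethoxy)benzene A9 are coupled with PdCl2(PPh3)2 in diethylamine, and the ortho hydroxyl then closes onto the ynone to give the flavone A7.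
- Merits: three simple components and mild conditions. The ring A regiochemistry is fixed by the iodine, since A8 would come from mono-iodination of a symmetric resorcinol, and A7 has a free 7-hydroxyl ready for prenylation. Alkyne A9 is easily made, and the flavone core is reached in fewer steps than in the chosen plan.
- Weak points: A7 has hydrogen at C3. The 3-hydroxyl must be added later by C3 metalation–oxidation or dioxirane epoxidation, which costs steps and endangers the prenyl alkene or forces a change of step order. Five-membered (aurone) closure competes with the six-membered one.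
- Comparison: the chosen plan carries O3 in ketone 16 from the start and needs no oxidation after the prenyl group is on.

Key step: step 4

Assumptions: enol ether 2 and diene 3 are written as single geometric isomers (Z, and 1Z,3Z); isomer mixtures would serve equally, because both geometries vanish on aromatisation. MOM = methoxymethyl; prenyl = 3-methylbut-2-en-1-yl.

## Route

Step 1
Reactants: 1 methyl 4-methoxy-3-oxobutanoate (methyl 4-methoxyacetoacetate)
Product: 2 methyl (Z)-4-methoxy-3-(trimethylsilyloxy)but-2-enoate
Conditions: Me3SiCl, Et3N, hexane, rt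
Reagents that add atoms: chlorotrimethylsilane, C[Si](C)(C)Cl
Why: O-silylation of the β-keto ester enol under amine base, the standard first stage of bis-silyl dienolate preparation; the product is filtered from the ammonium salt and distilled.

Step 2
Reactants: 2 methyl (Z)-4-methoxy-3-(trimethylsilyloxy)but-2-enoate
Product: 3 (1Z,3Z)-1,4-dimethoxy-1,3-bis(trimethylsilyloxy)buta-1,3-diene
Conditions: LiN(i-Pr)2, THF, −78 °C; then Me3SiCl, −78 °C → rt; non-aqueous work-up, used crude
Reagents that add atoms: chlorotrimethylsilane, C[Si](C)(C)Cl
Why: Deprotonation of the vinylogous ester at the γ-carbon (the CH2 next to OMe) and O-silylation of the dienolate gives the 1,3-bis(silyloxy)diene, the usual second stage for such dienes; the moisture-sensitive product is used at once.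

Step 3
Reactants: 4 methyl propiolate
Product: 5 methyl 3-bromoprop-2-ynoate (methyl 3-bromopropiolate)
Conditions: N-bromosuccinimide, AgNO3 (10 mol%), acetone, rt
Reagents that add atoms: N-bromosuccinimide, O=C1CCC(=O)N1Br
Why: Silver-catalysed electrophilic bromination of a terminal alkyne through the silver acetylide, the standard preparation of 3-bromopropiolates; the volatile lachrymatory product is used promptly.

Step 4
Reactants: 3 (1Z,3Z)-1,4-dimethoxy-1,3-bis(trimethylsilyloxy)buta-1,3-diene; 5 methyl 3-bromoprop-2-ynoate
Product: 7 methyl 2-bromo-4,6-dihydroxy-3-methoxybenzoate, via cycloadduct 6 (not isolated)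
Conditions: toluene, 0 → 50 °C; then 1 M aq. HCl, THF, 0 °C → rt
Reagents that add atoms: none
Why: Diels–Alder cycloaddition then aromatisation, the known benzannulation of 1-alkoxy-1,3-bis(silyloxy)buta-1,3-dienes with alkynoates to resorcylates, here with a 3-bromoalkynoate as the two-carbon partner. The addition is a normal-demand, strongly asynchronous [4+2] process in which C4 of the diene (the methoxy-bearing terminus with the largest HOMO coefficient) bonds to the bromine-bearing β-carbon of 5 and the ketene acetal carbon C1 closes onto the α-carbon. Ring A is thus closed in one six-membered cycloaddition that forms C8–C8a and C4a–C5 and gives cyclohexa-1,4-diene 6. On acidic work-up the silyl ethers are hydrolysed, the mixed ketal carbon loses methanol, and the ring tautomerises irreversibly to arene 7. No stereocentre survives, since the two sp3 centres of 6 and the diene geometry are erased on aromatisation. The selectivity needed is the orientation of addition, secured by matching the most nucleophilic diene terminus with the ester β-carbon, which puts the methoxy carbon beside the C–Br carbon and the chelated hydroxyl beside the ester. Bromine lowers the alkyne LUMO, so no Lewis acid is needed and the pathway stays close enough to concerted that bromide should not be expelled from a long-lived zwitterion. The methoxy group on the future C8 is retained because the only sp3-bound ring hydrogen of 6 sits on that carbon and is the one lost together with the ketal methoxy group.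

Step 5
Reactants: 7 methyl 2-bromo-4,6-dihydroxy-3-methoxybenzoate; 8 prenyl bromide (1-bromo-3-methylbut-2-ene)
Product: 9 methyl 2-bromo-6-hydroxy-3-methoxy-4-(prenyloxy)benzoate
Conditions: K2CO3 (1.1 equiv), acetone, rt
Reagents that add atoms: none
Why: Williamson ether synthesis; the 4-hydroxyl (para to the ester, not hydrogen-bonded) is the more acidic and reactive, while the 6-hydroxyl is locked in a hydrogen bond to the ester carbonyl, as in the selective 4-O-alkylation of 2,4-dihydroxybenzoates.

Step 6
Reactants: 9 methyl 2-bromo-6-hydroxy-3-methoxy-4-(prenyloxy)benzoate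
Product: 10 methyl 2-bromo-3-methoxy-6-(methoxymethoxy)-4-(prenyloxy)benzoate
Conditions: NaH, DMF, 0 °C; then MOMCl, 0 °C → rt
Reagents that add atoms: chloromethyl methyl ether, COCCl
Why: Irreversible deprotonation breaks the chelate and the phenoxide is alkylated by the chloromethyl ether; the acetal survives all the basic steps that follow and leaves in mild acid at the end.

Step 7
Reactants: 10 methyl 2-bromo-3-methoxy-6-(methoxymethoxy)-4-(prenyloxy)benzoate
Product: 11 2-bromo-3-methoxy-6-(methoxymethoxy)-4-(prenyloxy)benzoic acid
Conditions: KOH (excess), MeOH–H2O, 75 °C; then 1 M HCl to pH 4 at 0 °C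
Reagents that add atoms: potassium hydroxide, [K+].[OH-]
Why: Saponification of a di-ortho-substituted benzoate needs heat and excess hydroxide, which the ethers, acetal and aryl bromide tolerate; cold, controlled acidification keeps the MOM group and avoids decarboxylation of the electron-rich acid.

Step 8
Reactants: 12 acetovanillone (1-(4-hydroxy-3-methoxyphenyl)ethan-1-one)
Product: 13 2-bromo-1-(4-hydroxy-3-methoxyphenyl)ethan-1-one
Conditions: CuBr2 (2 equiv), EtOAc–CHCl3, reflux
Reagents that add atoms: copper dibromide, [Cu+2].[Br-].[Br-]
Why: Selective α-monobromination of an aryl methyl ketone by CuBr2 through the copper enolate; the free phenol and the ring are left alone under these heterogeneous conditions.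

Step 9
Reactants: 13 2-bromo-1-(4-hydroxy-3-methoxyphenyl)ethan-1-one
Product: 15 2-hydroxy-1-(4-hydroxy-3-methoxyphenyl)ethan-1-one, via formate ester 14 (not isolated)
Conditions: HCO2Na, EtOH–H2O, reflux
Reagents that add atoms: sodium formate, [Na+].[O-]C=O
Why: SN2 displacement of the phenacyl bromide by the weakly basic formate (no phenoxide is formed, so self-alkylation is avoided), followed by solvolysis of the labile formate ester in the same pot.

Step 10
Reactants: 15 2-hydroxy-1-(4-hydroxy-3-methoxyphenyl)ethan-1-one
Product: 16 2-(methoxymethoxy)-1-[3-methoxy-4-(methoxymethoxy)phenyl]ethan-1-one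
Conditions: MOMCl (2.5 equiv), i-Pr2NEt, CH2Cl2, 0 °C → rt
Reagents that add atoms: chloromethyl methyl ether, COCCl
Why: Double O-alkylation with the chloromethyl ether and a tertiary amine protects the phenol and the primary alcohol in one operation.

Step 11
Reactants: 11 2-bromo-3-methoxy-6-(methoxymethoxy)-4-(prenyloxy)benzoic acid; 16 2-(methoxymethoxy)-1-[3-methoxy-4-(methoxymethoxy)phenyl]ethan-1-one
Product: 18 racemic 1-[2-bromo-3-methoxy-6-(methoxymethoxy)-4-(prenyloxy)phenyl]-2-(methoxymethoxy)-3-[3-methoxy-4-(methoxymethoxy)phenyl]propane-1,3-dione, via acid chloride 17 (not isolated)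
Conditions: (a) 11, 1-chloro-N,N,2-trimethylprop-1-en-1-amine, CH2Cl2, 0 °C → rt, evaporate; (b) 16 (2.1 equiv), LiN(SiMe3)2 (2.0 equiv), THF, −78 °C, then 17 in THF, −78 → −20 °C; aq. NH4Cl
Reagents that add atoms: none
Why: Claisen-type C-acylation of a ketone enolate; the α-chloroenamine makes the acid chloride without free HCl, so the acetals survive, and the chelated lithium enolate of the α-alkoxy ketone is acylated at carbon, with the second equivalent of enolate deprotonating the more acidic diketone to stop over-acylation.

Step 12
Reactants: 18 racemic 1-[2-bromo-3-methoxy-6-(methoxymethoxy)-4-(prenyloxy)phenyl]-2-(methoxymethoxy)-3-[3-methoxy-4-(methoxymethoxy)phenyl]propane-1,3-dione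
Product: 19 8-methoxy-3,5-bis(methoxymethoxy)-2-[3-methoxy-4-(methoxymethoxy)phenyl]-7-(prenyloxy)-4H-chromen-4-one
Conditions: CuI (10 mol%), 1,10-phenanthroline (20 mol%), K2CO3, DMF, 90 °C
Reagents that add atoms: none
Why: Intramolecular Ullmann-type O-arylation of a 1-(2-bromoaryl)-1,3-diketone enolate, a known chromone closure; only the distal carbonyl oxygen can reach the C–Br carbon (six-membered ring), the ortho acyl group assists insertion of monovalent copper, and the temperature stays well below that of aryl prenyl ether rearrangement.

Step 13
Reactants: 19 8-methoxy-3,5-bis(methoxymethoxy)-2-[3-methoxy-4-(methoxymethoxy)phenyl]-7-(prenyloxy)-4H-chromen-4-one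
Product: 20 3,5-dihydroxy-2-(4-hydroxy-3-methoxyphenyl)-8-methoxy-7-(prenyloxy)-4H-chromen-4-one (target)
Conditions: 3 M aq. HCl, MeOH–THF, 40 °C
Reagents that add atoms: none
Why: Acid-catalysed acetal cleavage of the three MOM ethers; those on O5 and O3 are activated by the neighbouring carbonyl, and dilute acid at moderate temperature is used so that the allylic prenyl ether is not ionised.

## Compound list

1 | methyl 4-methoxy-3-oxobutanoate | COCC(=O)CC(=O)OC | starting material
2 | methyl (Z)-4-methoxy-3-(trimethylsilyloxy)but-2-enoate | COC/C(O[Si](C)(C)C)=C/C(=O)OC | intermediate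
3 | (1Z,3Z)-1,4-dimethoxy-1,3-bis(trimethylsilyloxy)buta-1,3-diene | CO/C=C(O[Si](C)(C)C)/C=C(/OC)O[Si](C)(C)C | intermediate
4 | methyl propiolate | C#CC(=O)OC | starting material
5 | methyl 3-bromoprop-2-ynoate | COC(=O)C#CBr | intermediate
6 | methyl 2-bromo-3,6-dimethoxy-4,6-bis(trimethylsilyloxy)cyclohexa-1,4-diene-1-carboxylate (racemic diastereomer mixture) | COC(=O)C1=C(Br)C(OC)C(O[Si](C)(C)C)=CC1(OC)O[Si](C)(C)C | intermediate (not isolated)
7 | methyl 2-bromo-4,6-dihydroxy-3-methoxybenzoate | COC(=O)c1c(O)cc(O)c(OC)c1Br | intermediate
8 | prenyl bromide (1-bromo-3-methylbut-2-ene) | CC(C)=CCBr | starting material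
9 | methyl 2-bromo-6-hydroxy-3-methoxy-4-[(3-methylbut-2-en-1-yl)oxy]benzoate | COC(=O)c1c(O)cc(OCC=C(C)C)c(OC)c1Br | intermediate
10 | methyl 2-bromo-3-methoxy-6-(methoxymethoxy)-4-[(3-methylbut-2-en-1-yl)oxy]benzoate | COCOc1cc(OCC=C(C)C)c(OC)c(Br)c1C(=O)OC | intermediate
11 | 2-bromo-3-methoxy-6-(methoxymethoxy)-4-[(3-methylbut-2-en-1-yl)oxy]benzoic acid | COCOc1cc(OCC=C(C)C)c(OC)c(Br)c1C(=O)O | intermediate
12 | acetovanillone (1-(4-hydroxy-3-methoxyphenyl)ethan-1-one) | CC(=O)c1ccc(O)c(OC)c1 | starting material
13 | 2-bromo-1-(4-hydroxy-3-methoxyphenyl)ethan-1-one | COc1cc(C(=O)CBr)ccc1O | intermediate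
14 | 2-(4-hydroxy-3-methoxyphenyl)-2-oxoethyl formate | COc1cc(C(=O)COC=O)ccc1O | intermediate (not isolated)
15 | 2-hydroxy-1-(4-hydroxy-3-methoxyphenyl)ethan-1-one | COc1cc(C(=O)CO)ccc1O | intermediate
16 | 2-(methoxymethoxy)-1-[3-methoxy-4-(methoxymethoxy)phenyl]ethan-1-one | COCOCC(=O)c1ccc(OCOC)c(OC)c1 | intermediate
17 | 2-bromo-3-methoxy-6-(methoxymethoxy)-4-[(3-methylbut-2-en-1-yl)oxy]benzoyl chloride | COCOc1cc(OCC=C(C)C)c(OC)c(Br)c1C(=O)Cl | intermediate (not isolated)
18 | racemic 1-[2-bromo-3-methoxy-6-(methoxymethoxy)-4-[(3-methylbut-2-en-1-yl)oxy]phenyl]-2-(methoxymethoxy)-3-[3-methoxy-4-(methoxymethoxy)phenyl]propane-1,3-dione | COCOC(C(=O)c1ccc(OCOC)c(OC)c1)C(=O)c1c(Br)c(OC)c(OCC=C(C)C)cc1OCOC | intermediate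
19 | 8-methoxy-3,5-bis(methoxymethoxy)-2-[3-methoxy-4-(methoxymethoxy)phenyl]-7-[(3-methylbut-2-en-1-yl)oxy]-4H-chromen-4-one | COCOc1ccc(-c2oc3c(OC)c(OCC=C(C)C)cc(OCOC)c3c(=O)c2OCOC)cc1OC | intermediate
20 | 3,5-dihydroxy-2-(4-hydroxy-3-methoxyphenyl)-8-methoxy-7-[(3-methylbut-2-en-1-yl)oxy]-4H-chromen-4-one | COc1cc(-c2oc3c(OC)c(OCC=C(C)C)cc(O)c3c(=O)c2O)ccc1O | target

## Step count and least certain steps

Total: 13 steps. Longest linear sequence: 9 steps (1, 2, 4, 5, 6, 7, 11, 12, 13).

**Step 4 (key step).** The most likely failure is expulsion of bromide after the first C–C bond has formed (conjugate addition–elimination) in place of ring closure, because the diene is a strong carbon nucleophile and the intermediate vinyl anion has a β-leaving group. Thermal degradation of the bromoalkyne, loss of the silyloxy group in place of the methoxy group at the ketal carbon, and exchange of the vinylogous bromide by solvent before aromatisation are lesser risks.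

Fallback: the halogen is kept out of the ring-forming event and introduced afterwards by directed metalation. Diene 3 and methyl propiolate 4 are heated in toluene and worked up with acid, the established pairing for such dienes, to give methyl 2,4-dihydroxy-5-methoxybenzoate F1. Silylation (t-BuMe2SiCl, imidazole, DMF) gives methyl 2,4-bis(tert-butyldimethylsilyloxy)-5-methoxybenzoate F2. Its only C–H flanked by the ester and the methoxy group is magnesiated with TMPMgCl·LiCl (TMP = 2,2,6,6-tetramethylpiperidide) in THF; the bulky, weakly directing silyloxy groups shield the other position. Quenching with BrCCl2CCl2Br gives methyl 2-bromo-4,6-bis(tert-butyldimethylsilyloxy)-3-methoxybenzoate F3. Bu4NF in THF removes both silyl groups and returns the route to 7.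

**Step 11.** The enolate may be acylated at oxygen instead of carbon, the di-ortho-substituted acid chloride may react slowly, and the acid chloride may lose its ortho MOM group by closing onto the acetal oxygen. The hindered saponification of step 7 is an upstream weakness of the same bond construction.

Fallback: the C3–C4 bond is made by aldol addition at the aldehyde oxidation level, which is far less sensitive to ortho substitution. Ester 10 is reduced with i-Bu2AlH (CH2Cl2, −78 → 0 °C) to [2-bromo-3-methoxy-6-(methoxymethoxy)-4-(prenyloxy)phenyl]methanol F4 and oxidised with MnO2 to 2-bromo-3-methoxy-6-(methoxymethoxy)-4-(prenyloxy)benzaldehyde F5. Addition of the lithium enolate of 16 (LiN(SiMe3)2, THF, −78 °C) gives the β-hydroxy ketone 3-[2-bromo-3-methoxy-6-(methoxymethoxy)-4-(prenyloxy)phenyl]-3-hydroxy-2-(methoxymethoxy)-1-[3-methoxy-4-(methoxymethoxy)phenyl]propan-1-one F6 as a diastereomer mixture. Oxidation with 2-iodoxybenzoic acid in DMSO returns the route to diketone 18. This path bypasses steps 7 and 11.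

**Step 12.** Insertion of copper into the crowded, electron-rich C–Br bond may be slow, so that protodebromination or retro-Claisen cleavage of the diketone by hot carbonate takes over.

Fallback: the C8a–O bond is made intermolecularly and the ring closed by dehydration. Diketone 18 is hydroxylated at the C–Br carbon under zerovalent palladium catalysis (Pd2(dba)3 with 2-(di-tert-butylphosphino)-2',4',6'-triisopropylbiphenyl, benzaldoxime as hydroxide surrogate, Cs2CO3, DMF, 80 °C) to give 1-[2-hydroxy-3-methoxy-6-(methoxymethoxy)-4-(prenyloxy)phenyl]-2-(methoxymethoxy)-3-[3-methoxy-4-(methoxymethoxy)phenyl]propane-1,3-dione F7, which is identical in structure with diketone A1 of the first alternative. Its cyclic hemiketal form is dehydrated under buffered conditions (SOCl2, pyridine, CH2Cl2, 0 °C), so that the O5 MOM group stays on until ring C is closed. The route is rejoined at 19.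

**Step 13.** Acid may ionise the allylic aryl ether while the acetals are being cleaved, with loss or migration of the prenyl group.

Fallback: the prenyl group is given up and put back last. Treating 19 with HCl in refluxing MeOH removes all four acid-labile groups to give 3,5,7-trihydroxy-2-(4-hydroxy-3-methoxyphenyl)-8-methoxy-4H-chromen-4-one F8. Its 7-hydroxyl, the most acidic of the four, is alkylated with prenyl bromide 8 (1 equiv, K2CO3 1 equiv, acetone–DMF, rt) to reach 20. Selectivity against the 4'-hydroxyl is the weak point of this detour.

## Further compounds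

F1 | step 4 | methyl 2,4-dihydroxy-5-methoxybenzoate | COC(=O)c1cc(OC)c(O)cc1O
F2 | step 4 | methyl 2,4-bis[(tert-butyldimethylsilyl)oxy]-5-methoxybenzoate | COC(=O)c1cc(OC)c(O[Si](C)(C)C(C)(C)C)cc1O[Si](C)(C)C(C)(C)C
F3 | step 4 | methyl 2-bromo-4,6-bis[(tert-butyldimethylsilyl)oxy]-3-methoxybenzoate | COC(=O)c1c(Br)c(OC)c(O[Si](C)(C)C(C)(C)C)cc1O[Si](C)(C)C(C)(C)C
F4 | step 11 | [2-bromo-3-methoxy-6-(methoxymethoxy)-4-[(3-methylbut-2-en-1-yl)oxy]phenyl]methanol | COCOc1cc(OCC=C(C)C)c(OC)c(Br)c1CO
F5 | step 11 | 2-bromo-3-methoxy-6-(methoxymethoxy)-4-[(3-methylbut-2-en-1-yl)oxy]benzaldehyde | COCOc1cc(OCC=C(C)C)c(OC)c(Br)c1C=O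
F6 | step 11 | 3-[2-bromo-3-methoxy-6-(methoxymethoxy)-4-[(3-methylbut-2-en-1-yl)oxy]phenyl]-3-hydroxy-2-(methoxymethoxy)-1-[3-methoxy-4-(methoxymethoxy)phenyl]propan-1-one (racemic diastereomer mixture) | COCOC(C(O)c1c(Br)c(OC)c(OCC=C(C)C)cc1OCOC)C(=O)c1ccc(OCOC)c(OC)c1
F7 | step 12 | racemic 1-[2-hydroxy-3-methoxy-6-(methoxymethoxy)-4-[(3-methylbut-2-en-1-yl)oxy]phenyl]-2-(methoxymethoxy)-3-[3-methoxy-4-(methoxymethoxy)phenyl]propane-1,3-dione | COCOC(C(=O)c1ccc(OCOC)c(OC)c1)C(=O)c1c(O)c(OC)c(OCC=C(C)C)cc1OCOC
F8 | step 13 | 3,5,7-trihydroxy-2-(4-hydroxy-3-methoxyphenyl)-8-methoxy-4H-chromen-4-one | COc1cc(-c2oc3c(OC)c(O)cc(O)c3c(=O)c2O)ccc1O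
A1 | alternative 1 | racemic 1-[2-hydroxy-3-methoxy-6-(methoxymethoxy)-4-[(3-methylbut-2-en-1-yl)oxy]phenyl]-2-(methoxymethoxy)-3-[3-methoxy-4-(methoxymethoxy)phenyl]propane-1,3-dione | COCOC(C(=O)c1ccc(OCOC)c(OC)c1)C(=O)c1c(O)c(OC)c(OCC=C(C)C)cc1OCOC
A2 | alternative 1 | 1-[2-hydroxy-3-methoxy-6-(methoxymethoxy)-4-[(3-methylbut-2-en-1-yl)oxy]phenyl]-2-(methoxymethoxy)ethan-1-one | COCOCC(=O)c1c(O)c(OC)c(OCC=C(C)C)cc1OCOC
A3 | alternative 1 | 4-bromo-2-methoxy-1-(methoxymethoxy)benzene | COCOc1ccc(Br)cc1OC
A4 | alternative 2 | 3,5-bis(benzyloxy)-2-[4-(benzyloxy)-3-methoxyphenyl]-7-hydroxy-8-methoxy-4H-chromen-4-one | COc1cc(-c2oc3c(OC)c(O)cc(OCc4ccccc4)c3c(=O)c2OCc2ccccc2)ccc1OCc1ccccc1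
A5 | alternative 2 | 5-(benzyloxy)-2-methoxybenzene-1,3-diol | COc1c(O)cc(OCc2ccccc2)cc1O
A6 | alternative 2 | racemic ethyl 2-(benzyloxy)-3-[4-(benzyloxy)-3-methoxyphenyl]-3-oxopropanoate | CCOC(=O)C(OCc1ccccc1)C(=O)c1ccc(OCc2ccccc2)c(OC)c1
A7 | alternative 3 | 7-hydroxy-8-methoxy-5-(methoxymethoxy)-2-[3-methoxy-4-(methoxymethoxy)phenyl]-4H-chromen-4-one | COCOc1ccc(-c2cc(=O)c3c(OCOC)cc(O)c(OC)c3o2)cc1OC
A8 | alternative 3 | 4-iodo-2-methoxy-5-(methoxymethoxy)benzene-1,3-diol | COCOc1cc(O)c(OC)c(O)c1I
A9 | alternative 3 | 4-ethynyl-2-methoxy-1-(methoxymethoxy)benzene | COCOc1ccc(C#C)cc1OC
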